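Decide which set-up gets the next charge. The aim is to keep target, as a share of all that became target or over-reaction product.

| flask | starting material | reagent | second substrate | third substrate | remark | time |
|---|---|---|---|---|---|---|
| beta | 1 M | 1.3 M | 0.50 M | 1 M | run made earlier |  |
| epsilon | 1 M | 1.3 M | 0.50 M | 1.4 M | run made earlier |  |
| theta | 1 M | 1.3 M | 0.50 M | 2.2 M | run made earlier |  |
| teal | 1.0 M | 1.30 M | 0.500 M (fed, over 3.20 min) | 1.00 M | all but second substrate at the start; second substrate goes in evenly over 3.20 min, the run ends at 4.0 min | 4.0 min |
| blue | 1.0 M | 1.30 M | 0.500 M | 1.00 M | everything together in a closed stirred flask, run for 4.0 min | 4.0 min |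
| red | 1.0 M | 1.30 M | 0.500 M | 1.00 M | a single well-mixed tank run continuously and read at steady state, 4.0 min in it on average |  |
| green | 1.0 M | 1.30 M | 0.500 M | 1.00 M (fed, over 3.20 min) | all but third substrate at the start; third substrate goes in evenly over 3.20 min, the run ends at 4.0 min | 4.0 min |

| run | time / min | target / % | over-reaction product / % |
|---|---|---|---|
| beta | 0.200 | 31.2 | 1.2 |
| beta | 0.333 | 37.2 | 4.3 |
| beta | 0.667 | 38.3 | 12.1 |
| beta | 1.33 | 32.2 | 23.8 |
| beta | 2.50 | 17.6 | 39.0 |
| epsilon | 0.250 | 31.1 | 2.3 |
| epsilon | 0.833 | 32.6 | 12.7 |
| epsilon | 1.33 | 25.2 | 21.2 |
| epsilon | 2.50 | 13.6 | 33.8 |
| epsilon | 3.00 | 10.5 | 36.4 |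
| theta | 0.667 | 25.9 | 8.6 |
| theta | 1.33 | 18.8 | 16.1 |
| theta | 2.00 | 12.4 | 22.4 |
| theta | 2.50 | 9.3 | 24.6 |
| theta | 3.00 | 8.1 | 26.9 |

(scatter of a reading: 0.5 percentage points)

- the stated concentrations are those of everything mixed, before any reaction; amounts are the same in each set-up
- the feed brings no volume worth counting
- the earlier runs were made in a closed, stirred flask

* the set-up with the highest share of target in all that became target or over-reaction product, at the outlet or at the end ("none" if the first two lie within 2 percentage points) (teal / blue / red / green / none)
* share of target in all that became target or over-reaction product, at the outlet or at the end, teal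
* share of target in all that became target or over-reaction product, at the outlet or at the end, blue
* share of target in all that became target or over-reaction product, at the outlet or at the end, red
* share of target in all that became target or over-reaction product, at the outlet or at the end, green

1. Work with the fraction of target left, not the fraction made. In the beta run, target plus over-reaction product reads 56.0% at 1.33 min and 56.6% at 2.50 min, so treat the fall of target over that stretch as passage into over-reaction product.

2. Take the ageing constant, the drop in the logarithm of target per minute over that stretch: it reads 0.516 min⁻¹. For this first-order loss, the fraction left after a time is the exponential of minus the constant times that time.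

3. Reckon blue by continuing beta, which has the same charge in the same kind of flask. The share at 2.50 min is 31.1%, and ageing on to 4.0 min leaves 14.3%.

4. Reckon red from two exits. At steady state, target leaves the tank by the outflow or by ageing, so the fraction left is one over one plus the constant times the mean time. That product is the Damköhler number, here 2.07, which gives 32.6%, more than blue.

5. Expect teal and green near blue, as a judgement and not a reckoning: both are fed flasks read at 4.0 min, with starting material and reagent together from the start.

6. Charge the tank and leave the feeds out.

The forecast also picks red, with teal 20%, blue 14%, red 32% and green 17%, and it says of red that “the tank holds target only briefly on average”. Its teal stands above my estimate.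

Red gives 31.6%, above teal 14.0%, blue 13.8% and green 14.9%.

    starting material + reagent → target (k = 0.0390 M⁻¹ s⁻¹)
    second substrate + reagent → second product (k = 0.00700 M⁻¹ s⁻¹)
    third substrate + reagent → third product (k = 0.0490 M⁻¹ s⁻¹)
    target → over-reaction product (k = 0.00900 s⁻¹)

Teal came in under the forecast's 20%, at 14.0% beside blue's 13.8%. Now carry the ageing constant to the epsilon run, whose share is 22.5% at 3.00 min. Ageing on to 4.0 min leaves a fraction 59.7%, which makes 13.4%, and the epsilon run at that time has a share of 13.1%.

The data were computed from invented constants.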